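**Retrosynthetic overview**
- Last bond: the C5–C8' biaryl bond, by Negishi coupling of a 5-bromo-tetrahydroisoquinoline with a 1-naphthylzinc reagent.
- Nitrogen ring: an o-acetylaryl acetone (a 1,5-diketone, the polyketide equivalent) is aminated at the acetonyl ketone by an (S)-selective transaminase and closes spontaneously to the cyclic imine (sets C3). cis-Hydride reduction then sets C1, and N-methylation follows in the same pot.
- That diketone comes from 3,5-dimethoxyphenylacetone by ring C-acetylation through a 2-benzopyrylium salt.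
- Naphthalene second ring: aldol cyclodehydration of the analogous o-acetylaryl acetone, made by insertion of 3-methoxybenzyne into acetylacetone. Bromine is placed para to OMe before this ring exists.
- Ring order: heterocycle (isoquinoline arm), carbocycle (naphthalene arm), then union of the two halves.

Assumption: the SMILES fixes only C1 (R) and C3 (S, i.e. 1,3-cis) and gives no descriptor for the hindered C5–C8' axis, so the coupling product is taken as the atropisomer mixture, separable by HPLC if one rotamer is wanted.

**Route**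

Step 1
Reactants: 1 1-(3,5-dimethoxyphenyl)propan-2-one
Product: 3 1-(2-acetyl-3,5-dimethoxyphenyl)propan-2-one, via benzopyrylium triflate 2 (not isolated)
Conditions: Ac2O, TfOH (1.1 equiv), 0 °C → rt; then aq. NaHCO3/EtOAc, 0 °C → rt
Reagents that add atoms: acetic anhydride CC(=O)OC(C)=O; water O
Why: Friedel–Crafts C-acetylation at the ring position ortho to the acetonyl chain (para to one OMe, ortho to the other) is followed by cyclodehydration of the ketone oxygen onto the new acyl group to give the 2-benzopyrylium salt, whose pseudobase ring-opens in bicarbonate to the 1,5-diketone.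

Step 2
Reactants: 3 1-(2-acetyl-3,5-dimethoxyphenyl)propan-2-one
Product: 5 (3S)-6,8-dimethoxy-1,3-dimethyl-3,4-dihydroisoquinoline, via amino ketone 4 (not isolated)
Conditions: (S)-selective ω-transaminase (e.g. ATA-113), PLP (1 mM), i-PrNH2 (5 equiv), K2HPO4/KH2PO4 buffer pH 7.5, 10% DMSO, 30 °C; basify to pH 11, extract
Reagents that add atoms: isopropylamine CC(C)N
Why: Proposed new method: the PLP-dependent transaminase should aminate only the unhindered benzyl methyl ketone (the di-ortho-substituted aryl ketone does not fit the active site), with methyl in the small pocket so that C3 is set as S, and the amine then condenses spontaneously with the ortho aryl ketone to the conjugated six-membered imine, which pulls the transamination equilibrium forward just as in the biosynthetic ring closure, the closest known reaction type being transaminase monoamination of aliphatic 1,5-diketones with spontaneous cyclisation to chiral Δ1-piperideines.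

Step 3
Reactants: 5 (3S)-6,8-dimethoxy-1,3-dimethyl-3,4-dihydroisoquinoline
Product: 7 (1R,3S)-6,8-dimethoxy-1,2,3-trimethyl-1,2,3,4-tetrahydroisoquinoline, via cis-N-H tetrahydroisoquinoline 6 (not isolated)
Conditions: NaBH4, MeOH, −20 → 0 °C; then 37% aq. HCHO, rt; then NaBH4, 0 °C
Reagents that add atoms: formaldehyde C=O
Why: Substrate-controlled imine reduction delivers hydride to C1 of the half-chair from the face opposite the C3 methyl, giving the 1,3-diequatorial cis amine (1R from 3S), and reductive amination with formaldehyde then methylates nitrogen without touching either stereocentre.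

Step 4
Reactants: 7 (1R,3S)-6,8-dimethoxy-1,2,3-trimethyl-1,2,3,4-tetrahydroisoquinoline
Product: 8 (1R,3S)-5-bromo-6,8-dimethoxy-1,2,3-trimethyl-1,2,3,4-tetrahydroisoquinoline
Conditions: NBS (1.0 equiv), AcOH, rt, dark; aq. Na2CO3 work-up
Reagents that add atoms: N-bromosuccinimide O=C1CCC(=O)N1Br
Why: Electrophilic aromatic bromination goes to C5 (para to the 8-OMe, ortho to the 6-OMe) rather than C7 (flanked by two OMe groups), while the amine is protected as its ammonium salt in AcOH.

Step 5
Reactants: 9 3-methoxy-2-(trimethylsilyl)phenyl trifluoromethanesulfonate; 10 pentane-2,4-dione (acetylacetone, 1.5 equiv)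
Product: 12 1-(2-acetyl-3-methoxyphenyl)propan-2-one, via 3-methoxybenzyne 11 (not isolated)
Conditions: KF, 18-crown-6, THF, 0 °C → rt
Reagents that add atoms: none
Why: Aryne acyl-alkylation (formal insertion into the C–C bond of the 1,3-diketone): the enolate attacks the aryne carbon meta to OMe, the resulting ortho-methoxy aryl anion adds to a carbonyl, and the benzocyclobutenoxide fragments, leaving acetyl next to OMe and acetonyl on the adjacent carbon.

Step 6
Reactants: 12 1-(2-acetyl-3-methoxyphenyl)propan-2-one
Product: 13 1-(2-acetyl-6-bromo-3-methoxyphenyl)propan-2-one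
Conditions: NBS (1.05 equiv), MeCN, 0 °C → rt, dark
Reagents that add atoms: N-bromosuccinimide O=C1CCC(=O)N1Br
Why: Electrophilic aromatic bromination occurs para to the methoxy group (meta to the twisted acetyl), and because the second ring is not yet formed the usual competition from the more electron-rich methyl-bearing naphthalene ring cannot arise.

Step 7
Reactants: 13 1-(2-acetyl-6-bromo-3-methoxyphenyl)propan-2-one
Product: 15 1-bromo-4,5-dimethoxy-7-methylnaphthalene, via bromonaphthol 14 (not isolated)
Conditions: KOH (3 equiv), DMSO, rt; then MeI, rt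
Reagents that add atoms: iodomethane CI
Why: Intramolecular aldol condensation of the aryl methyl ketone enolate onto the more electrophilic aliphatic ketone, then dehydration and enolisation, gives the 1-naphthol as in polyketide folding, and the naphtholate is then O-methylated (Williamson ether synthesis).

Step 8
Reactants: 15 1-bromo-4,5-dimethoxy-7-methylnaphthalene (1.3 equiv); 8 (1R,3S)-5-bromo-6,8-dimethoxy-1,2,3-trimethyl-1,2,3,4-tetrahydroisoquinoline
Product: 18 (1R,3S)-5-(4,5-dimethoxy-7-methylnaphthalen-1-yl)-6,8-dimethoxy-1,2,3-trimethyl-1,2,3,4-tetrahydroisoquinoline, via (4,5-dimethoxy-7-methylnaphthalen-1-yl)lithium 16 (not isolated), via (4,5-dimethoxy-7-methylnaphthalen-1-yl)zinc chloride 17 (not isolated)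
Conditions: 15, n-BuLi, THF, −78 °C; ZnCl2, −78 °C → rt; then 8, Pd2(dba)3 (2 mol%), SPhos (8 mol%), THF, 65 °C
Reagents that add atoms: none
Why: Bromine–lithium exchange and transmetalation give an arylzinc that undergoes Negishi coupling after oxidative addition of zerovalent palladium (bulky biarylphosphine ligand) into the hindered electron-rich bromide, with C1 and C3 untouched and the new axis formed as an atropisomer mixture.

**Compound list**
1 | 1-(3,5-dimethoxyphenyl)propan-2-one | COc1cc(OC)cc(CC(C)=O)c1 | starting material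
2 | 6,8-dimethoxy-1,3-dimethylisochromenylium (2-benzopyrylium) trifluoromethanesulfonate | COc1cc(OC)c2c(C)[o+]c(C)cc2c1.[O-]S(=O)(=O)C(F)(F)F | intermediate
3 | 1-(2-acetyl-3,5-dimethoxyphenyl)propan-2-one | COc1cc(OC)c(C(C)=O)c(CC(C)=O)c1 | intermediate
4 | 1-{2-[(2S)-2-aminopropyl]-4,6-dimethoxyphenyl}ethan-1-one | COc1cc(OC)c(C(C)=O)c(C[C@H](C)N)c1 | intermediate
5 | (3S)-6,8-dimethoxy-1,3-dimethyl-3,4-dihydroisoquinoline | COc1cc(OC)c2c(c1)C[C@H](C)N=C2C | intermediate
6 | (1R,3S)-6,8-dimethoxy-1,3-dimethyl-1,2,3,4-tetrahydroisoquinoline | COc1cc(OC)c2c(c1)C[C@H](C)N[C@@H]2C | intermediate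
7 | (1R,3S)-6,8-dimethoxy-1,2,3-trimethyl-1,2,3,4-tetrahydroisoquinoline | COc1cc(OC)c2c(c1)C[C@H](C)N(C)[C@@H]2C | intermediate
8 | (1R,3S)-5-bromo-6,8-dimethoxy-1,2,3-trimethyl-1,2,3,4-tetrahydroisoquinoline | COc1cc(OC)c2c(c1Br)C[C@H](C)N(C)[C@@H]2C | intermediate
9 | 3-methoxy-2-(trimethylsilyl)phenyl trifluoromethanesulfonate | COc1cccc(OS(=O)(=O)C(F)(F)F)c1[Si](C)(C)C | starting material
10 | pentane-2,4-dione (acetylacetone) | CC(=O)CC(C)=O | starting material
11 | 3-methoxybenzyne (3-methoxy-1,2-didehydrobenzene) | COC1=CC=CC#C1 | intermediate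
12 | 1-(2-acetyl-3-methoxyphenyl)propan-2-one | COc1cccc(CC(C)=O)c1C(C)=O | intermediate
13 | 1-(2-acetyl-6-bromo-3-methoxyphenyl)propan-2-one | COc1ccc(Br)c(CC(C)=O)c1C(C)=O | intermediate
14 | 5-bromo-8-methoxy-3-methylnaphthalen-1-ol | COc1ccc(Br)c2cc(C)cc(O)c12 | intermediate
15 | 1-bromo-4,5-dimethoxy-7-methylnaphthalene | COc1ccc(Br)c2cc(C)cc(OC)c12 | intermediate
16 | (4,5-dimethoxy-7-methylnaphthalen-1-yl)lithium | [Li]c1ccc(OC)c2c(OC)cc(C)cc12 | intermediate
17 | (4,5-dimethoxy-7-methylnaphthalen-1-yl)zinc chloride | Cl[Zn]c1ccc(OC)c2c(OC)cc(C)cc12 | intermediate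
18 | (1R,3S)-5-(4,5-dimethoxy-7-methylnaphthalen-1-yl)-6,8-dimethoxy-1,2,3-trimethyl-1,2,3,4-tetrahydroisoquinoline | COc1cc(OC)c2c(c1-c1ccc(OC)c3c(OC)cc(C)cc13)C[C@H](C)N(C)[C@@H]2C | target

**Totals**
Total steps: 8. Longest linear sequence: 5 (steps 1, 2, 3, 4, 8); the naphthalene arm is 3 steps (5, 6, 7) before the union.

**Three steps most likely to fail, with fallbacks**

Step 2 (transaminase amination and ring closure of diketone 3). The ortho-acetyl group may slow the enzyme, and the 1,5-diketone can condense non-enzymatically with the amine donor to an isoquinolinium salt or cyclise by aldol reaction. The fallback sets out from 1 and comes back at 5. The same (S)-selective ω-transaminase with i-PrNH2 and PLP is applied to the simple arylacetone 1, a standard substrate class, to give (2S)-1-(3,5-dimethoxyphenyl)propan-2-amine F1. Ac2O and Et3N in CH2Cl2 convert it into N-[(2S)-1-(3,5-dimethoxyphenyl)propan-2-yl]acetamide F2. Bischler–Napieralski cyclisation (POCl3, MeCN, reflux) onto the ring position para to one methoxy group then gives 5, and the route continues with step 3.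

Step 6 (ring bromination of diketone 12). α-Bromination of the enolisable benzyl ketone, or premature aldol cyclisation, may compete. The fallback sets out from 12 and comes back at 15. KOH in MeOH cyclises 12 to 8-methoxy-3-methylnaphthalen-1-ol F3. Ac2O, pyridine and DMAP give 8-methoxy-3-methylnaphthalen-1-yl acetate F4, in which the methyl-bearing ring is deactivated. NBS in MeCN then brominates para to the methoxy group on the other ring to give 5-bromo-8-methoxy-3-methylnaphthalen-1-yl acetate F5. KOH in DMSO cleaves the acetate to the naphtholate of 14, and MeI in the same pot gives 15.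

Step 8 (Negishi coupling). Oxidative addition into the di-ortho-substituted, electron-rich amine-bearing bromide 8 may be slow, and the arylzinc may simply be protonated. The fallback reverses the polarity; it sets out from 8 and comes back at 18. Bromine–lithium exchange on 8 (n-BuLi, THF, −78 °C) and a quench with 2-isopropoxy-4,4,5,5-tetramethyl-1,3,2-dioxaborolane give (1R,3S)-6,8-dimethoxy-1,2,3-trimethyl-5-(4,4,5,5-tetramethyl-1,3,2-dioxaborolan-2-yl)-1,2,3,4-tetrahydroisoquinoline F6. Suzuki–Miyaura coupling of F6 with the unhindered naphthyl bromide 15 (Pd(OAc)2, SPhos, K3PO4, toluene/H2O, 100 °C) then gives 18.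

**Further compounds**
F1 | step 2 | (2S)-1-(3,5-dimethoxyphenyl)propan-2-amine | COc1cc(OC)cc(C[C@H](C)N)c1
F2 | step 2 | N-[(2S)-1-(3,5-dimethoxyphenyl)propan-2-yl]acetamide | COc1cc(OC)cc(C[C@H](C)NC(C)=O)c1
F3 | step 6 | 8-methoxy-3-methylnaphthalen-1-ol | COc1cccc2cc(C)cc(O)c12
F4 | step 6 | 8-methoxy-3-methylnaphthalen-1-yl acetate | COc1cccc2cc(C)cc(OC(C)=O)c12
F5 | step 6 | 5-bromo-8-methoxy-3-methylnaphthalen-1-yl acetate | COc1ccc(Br)c2cc(C)cc(OC(C)=O)c12
F6 | step 8 | (1R,3S)-6,8-dimethoxy-1,2,3-trimethyl-5-(4,4,5,5-tetramethyl-1,3,2-dioxaborolan-2-yl)-1,2,3,4-tetrahydroisoquinoline | COc1cc(OC)c2c(c1B1OC(C)(C)C(C)(C)O1)C[C@H](C)N(C)[C@@H]2C
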